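**Retrosynthetic overview**
1. The two formyl groups (C6', C8') and the free phenols come last, by hydrogenolysis and Vilsmeier–Haack formylation of the 5',7'-bis(benzyloxy) spirochroman.
2. Key disconnection: the O1'–C2 bond and the C3–C4 bond of the bicyclo[2.2.1]heptane (CMe2 to bridgehead) are made in one photoredox radical-cation cascade. The precursor is an open-chain phenol carrying a C2=CMe2 tetrasubstituted alkene and a cyclopent-3-enyl group. Ring order: dihydropyran ring first, then both carbocyclic rings of the bicycle at once.
3. Enabling feature: C3 (CMe2) is β to O1' through the spiro carbon C2 and 1,3 to bridgehead C4 across the cyclopentane ring C1–C7–C4–C5–C6. That ring is therefore a Cs-symmetric cyclopent-3-enyl substituent in disguise, and a radical at C3, born when O1' adds to the oxidised C2=CMe2 alkene, reaches it in 5-exo mode.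
4. The precursor comes from a ketone and acetone (McMurry), the ketone from a Weinreb amide and cyclopent-3-enylmagnesium bromide. The one catalysis-set stereocentre C4' comes from an iminium-catalysed Friedel–Crafts alkylation of 3,5-bis(benzyloxy)phenol with (E)-5-methylhex-2-enal; C2, C1 and C4 are relayed from C4' in the key step.

Key step: step 6

Assumption: the descriptors (1R,2R,4S,4'S) were derived from the given SMILES (ring oxygen endo on the bicycloheptane, isobutyl cis to the CMe2 carbon on the dihydropyran ring); (E)-5-methylhex-2-enal and 4-bromocyclopentene are taken as purchasable.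

**Step 1**
Reactants: 1 3,5-bis(benzyloxy)phenol; 2 (E)-5-methylhex-2-enal
Product: 3 (4S)-5,7-bis(benzyloxy)-4-(2-methylpropyl)chroman-2-ol (mixture of C2 anomers)
Conditions: (R)-α,α-diphenylprolinol TMS ether (20 mol %), PhCO2H (20 mol %), toluene, 0 °C
Reagents that add atoms: none
Why: Iminium-catalysed enantioselective Friedel–Crafts alkylation/hemiacetalisation of an electron-rich phenol with an enal: the arene carbon ortho to OH should attack the Cβ Si face of the (E)-iminium ion, anti to the diphenyl(silyloxy)methyl group of the (R)-catalyst, which sets C4 as S, and closure to the lactol prevents a second alkylation.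

**Step 2**
Reactants: 3 (4S)-5,7-bis(benzyloxy)-4-(2-methylpropyl)chroman-2-ol
Product: 4 (4S)-5,7-bis(benzyloxy)-4-(2-methylpropyl)chroman-2-one
Conditions: TEMPO (10 mol %), PhI(OAc)2, CH2Cl2, rt
Reagents that add atoms: none
Why: Oxoammonium (TEMPO) oxidation of a lactol to the lactone; the stereocentre is β to the carbonyl group and cannot epimerise.

**Step 3**
Reactants: 4 (4S)-5,7-bis(benzyloxy)-4-(2-methylpropyl)chroman-2-one
Product: 5 (3S)-3-[2,4-bis(benzyloxy)-6-hydroxyphenyl]-N-methoxy-N,5-dimethylhexanamide
Conditions: MeNH(OMe)·HCl, i-PrMgCl, THF, −20 to 0 °C; aq. NH4Cl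
Reagents that add atoms: N,O-dimethylhydroxylamine hydrochloride, CNOC.Cl
Why: Weinreb amide formation by aminolysis of an aryl ester with the chloromagnesium amide, driven by the phenoxide leaving group; the ring opens and frees the phenol needed later.

**Step 4**
Reactants: 5 (3S)-3-[2,4-bis(benzyloxy)-6-hydroxyphenyl]-N-methoxy-N,5-dimethylhexanamide; 6 4-bromocyclopent-1-ene
Product: 8 (3S)-3-[2,4-bis(benzyloxy)-6-hydroxyphenyl]-1-(cyclopent-3-en-1-yl)-5-methylhexan-1-one (in equilibrium with its ring-closed hemiketal form), via cyclopent-3-en-1-ylmagnesium bromide 7 (not isolated)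
Conditions: 6, Mg, THF, rt; then 5 (0.33 equiv relative to 7), THF, 0 °C to rt; aq. NH4Cl
Reagents that add atoms: none
Why: Weinreb ketone synthesis with a Grignard reagent: the first equivalent deprotonates the phenol, the next adds once, and the chelated tetrahedral intermediate should hold until the quench, so no tertiary alcohol is expected.

**Step 5**
Reactants: 8 (3S)-3-[2,4-bis(benzyloxy)-6-hydroxyphenyl]-1-(cyclopent-3-en-1-yl)-5-methylhexan-1-one
Product: 9 3,5-bis(benzyloxy)-2-[(4S)-6-(cyclopent-3-en-1-yl)-2,7-dimethyloct-6-en-4-yl]phenol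
Conditions: TiCl4, Zn, pyridine, THF, reflux; then 8 and acetone (5 equiv), reflux; aq. K2CO3
Reagents that add atoms: acetone, CC(C)=O
Why: Mixed McMurry reductive carbonyl coupling with excess acetone should give the tetrasubstituted isopropylidene alkene, which has no E/Z isomer; free phenols are tolerated in such couplings when excess low-valent titanium is used.

**Step 6**
Reactants: 9 3,5-bis(benzyloxy)-2-[(4S)-6-(cyclopent-3-en-1-yl)-2,7-dimethyloct-6-en-4-yl]phenol
Product: 12 (1R,2R,4S,4'S)-5',7'-bis(benzyloxy)-3,3-dimethyl-4'-(2-methylpropyl)spiro[bicyclo[2.2.1]heptane-2,2'-chromane], via tertiary chroman-2-ylpropan-2-yl radical 10 (not isolated), via secondary norbornan-5-yl radical 11 (not isolated)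
Conditions: 9-mesityl-10-methylacridinium BF4 (5 mol %), 2-phenylmalononitrile (20 mol %), 1,2-dichloroethane (0.02 M), 450 nm LEDs, rt, argon
Reagents that add atoms: none
Why: Proposed new method: the photoexcited acridinium oxidises the tetrasubstituted alkene of 9 to its radical cation, the phenol oxygen adds to the proximal alkene carbon and loses its proton to give the tertiary radical 10, this radical adds to one alkene carbon of the cyclopentenyl group to give the secondary radical 11, and 11 takes a hydrogen atom from 2-phenylmalononitrile, whose radical is reduced by the acridinyl radical and reprotonated, so that the whole is a redox-neutral isomerisation. The closest known reaction types are the acridinium-photocatalysed anti-Markovnikov hydroetherification of alkenols, the polar-radical-crossover cycloaddition in which the β-oxy radical closes 5-exo onto a second alkene before hydrogen-atom transfer, and the closure of 2-(cyclopent-3-enyl)ethyl radicals to 2-norbornyl radicals; what is new is their combination on a tetrasubstituted alkene that carries the acceptor ring on the attacked carbon. The dihydropyran ring closes 6-exo-trig through oxygen (7-endo attack at CMe2 is disfavoured by ring size), and the one C–C bond closes the five-membered ring C2–C1–C7–C4–C3 in 5-exo-trig mode and with it the six-membered ring C1–C2–C3–C4–C5–C6 of the bicyclo[2.2.1]heptane. The spiro centre C2 is controlled by C4': A(1,3) strain between the C3'–C4' bond and the cis-methyl group of the isopropylidene unit puts that unit pseudo-equatorial and the cyclopentenyl group axial in the chair-like transition state, and the isobutyl group stays pseudo-equatorial to avoid a 1,3-diaxial contact with the cyclopentenyl group, which gives the required cis relation of isobutyl and CMe2. The bridgeheads C1 and C4 are set together when the radical chooses between the two diastereotopic alkene carbons of the Cs-symmetric cyclopentenyl group; the transition state with the chroman CH2 exo and the ring oxygen endo avoids a gauche C/C contact with the C5–C6 bridge and should be preferred. The step needs alkene oxidation to lead to product although the trialkoxyphenol is of similar oxidation potential (hole transfer between the two is reversible and only the alkene radical cation has an irreversible exit), and it needs ring closure of 10 before hydrogen-atom transfer, which the weak carbon-acid donor, the high dilution and the gem-dialkyl substitution of the chain should secure.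

**Step 7**
Reactants: 12 (1R,2R,4S,4'S)-5',7'-bis(benzyloxy)-3,3-dimethyl-4'-(2-methylpropyl)spiro[bicyclo[2.2.1]heptane-2,2'-chromane]
Product: 13 (1R,2R,4S,4'S)-3,3-dimethyl-4'-(2-methylpropyl)spiro[bicyclo[2.2.1]heptane-2,2'-chromane]-5',7'-diol
Conditions: H2 (1 atm), 10 % Pd/C, EtOAc–MeOH, rt
Reagents that add atoms: none
Why: Hydrogenolysis of benzyl aryl ethers over palladium; after the cascade no alkene is left, and the tertiary alkyl aryl ether and the benzylic C–C bond are inert.

**Step 8**
Reactants: 13 (1R,2R,4S,4'S)-3,3-dimethyl-4'-(2-methylpropyl)spiro[bicyclo[2.2.1]heptane-2,2'-chromane]-5',7'-diol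
Product: 14 (1R,2R,4S,4'S)-5',7'-dihydroxy-3,3-dimethyl-4'-(2-methylpropyl)spiro[bicyclo[2.2.1]heptane-2,2'-chromane]-6',8'-dicarbaldehyde (CNP0150011.1)
Conditions: POCl3, DMF, MeCN, 0 °C to rt; then H2O, 50 °C
Reagents that add atoms: N,N-dimethylformamide (formyl carbon), CN(C)C=O; water (formyl oxygen), O
Why: Vilsmeier–Haack double formylation of a phloroglucinol-type ring at its only two free positions C6' and C8', each ortho or para to three oxygen substituents; no stereocentre is touched.

**Compound list**
1 | 3,5-bis(benzyloxy)phenol | Oc1cc(OCc2ccccc2)cc(OCc2ccccc2)c1 | starting material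
2 | (E)-5-methylhex-2-enal | CC(C)C/C=C/C=O | starting material
3 | (4S)-5,7-bis(benzyloxy)-4-(2-methylpropyl)chroman-2-ol | CC(C)C[C@H]1CC(O)Oc2cc(OCc3ccccc3)cc(OCc3ccccc3)c21 | intermediate
4 | (4S)-5,7-bis(benzyloxy)-4-(2-methylpropyl)chroman-2-one | CC(C)C[C@H]1CC(=O)Oc2cc(OCc3ccccc3)cc(OCc3ccccc3)c21 | intermediate
5 | (3S)-3-[2,4-bis(benzyloxy)-6-hydroxyphenyl]-N-methoxy-N,5-dimethylhexanamide | CC(C)C[C@@H](CC(=O)N(C)OC)c1c(O)cc(OCc2ccccc2)cc1OCc1ccccc1 | intermediate
6 | 4-bromocyclopent-1-ene | BrC1CC=CC1 | starting material
7 | cyclopent-3-en-1-ylmagnesium bromide | Br[Mg]C1CC=CC1 | intermediate (not isolated)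
8 | (3S)-3-[2,4-bis(benzyloxy)-6-hydroxyphenyl]-1-(cyclopent-3-en-1-yl)-5-methylhexan-1-one | CC(C)C[C@@H](CC(=O)C1CC=CC1)c1c(O)cc(OCc2ccccc2)cc1OCc1ccccc1 | intermediate
9 | 3,5-bis(benzyloxy)-2-[(4S)-6-(cyclopent-3-en-1-yl)-2,7-dimethyloct-6-en-4-yl]phenol | CC(C)C[C@@H](CC(=C(C)C)C1CC=CC1)c1c(O)cc(OCc2ccccc2)cc1OCc1ccccc1 | intermediate
10 | 2-[5,7-bis(benzyloxy)-2-(cyclopent-3-en-1-yl)-4-(2-methylpropyl)chroman-2-yl]propan-2-yl radical (configuration as in 12) | CC(C)C[C@H]1C[C@@]([C](C)C)(Oc2cc(OCc3ccccc3)cc(OCc3ccccc3)c21)C1CC=CC1 | intermediate (not isolated)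
11 | 5',7'-bis(benzyloxy)-3,3-dimethyl-4'-(2-methylpropyl)spiro[bicyclo[2.2.1]heptane-2,2'-chromane]-5-yl radical (configuration as in 12) | CC(C)C[C@H]1C[C@@]2(Oc3cc(OCc4ccccc4)cc(OCc4ccccc4)c31)[C@@H]1C[CH][C@@H](C1)C2(C)C | intermediate (not isolated)
12 | (1R,2R,4S,4'S)-5',7'-bis(benzyloxy)-3,3-dimethyl-4'-(2-methylpropyl)spiro[bicyclo[2.2.1]heptane-2,2'-chromane] | CC(C)C[C@H]1C[C@@]2(Oc3cc(OCc4ccccc4)cc(OCc4ccccc4)c31)[C@@H]1CC[C@@H](C1)C2(C)C | intermediate
13 | (1R,2R,4S,4'S)-3,3-dimethyl-4'-(2-methylpropyl)spiro[bicyclo[2.2.1]heptane-2,2'-chromane]-5',7'-diol | CC(C)C[C@H]1C[C@@]2(Oc3cc(O)cc(O)c31)[C@@H]1CC[C@@H](C1)C2(C)C | intermediate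
14 | (1R,2R,4S,4'S)-5',7'-dihydroxy-3,3-dimethyl-4'-(2-methylpropyl)spiro[bicyclo[2.2.1]heptane-2,2'-chromane]-6',8'-dicarbaldehyde | CC(C)C[C@H]1C[C@@]2(Oc3c(C=O)c(O)c(C=O)c(O)c31)[C@@H]1CC[C@@H](C1)C2(C)C | target

**Step count and risks**
Total steps: 8. Longest linear sequence: 8 steps (from 1 to 14).

Steps most likely to fail:

Step 6 (proposed new method). Four processes may defeat it:
- oxidation of the trialkoxyphenol in place of the alkene, followed by oxidative phenol coupling;
- hydrogen-atom transfer to the tertiary radical before ring closure, which would leave an uncyclised 2-isopropylchroman;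
- poor facial selectivity in the C–O closure (C2 epimer);
- poor discrimination of the two diastereotopic alkene carbons (oxygen exo on the bicycle).

Fallback with known chemistry, setting out from 9: phenylselenoetherification (PhSeCl, K2CO3, CH2Cl2, −78 °C) opens the seleniranium ion 6-exo by the phenol under the same allylic-strain control. It should give the isolable tertiary selenide (2R,4S)-5,7-bis(benzyloxy)-2-(cyclopent-3-en-1-yl)-4-(2-methylpropyl)-2-[2-(phenylselanyl)propan-2-yl]chromane F1, whose C2 epimers can be separated. Slow addition of Bu3SnH with AIBN in benzene at 80 °C then generates the same tertiary radical without any photooxidant and, at low stannane concentration, lets the 5-exo closure run before reduction. The route is rejoined at 12.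

Step 5. The mixed reductive coupling may fail through homocoupling of acetone, through sequestration of the ketone as its hemiketal or titanium phenoxide, through arrest at the pinacol stage, or through loss of benzyl ethers to low-valent titanium. Fallback, setting out from 8: addition of dilithiated isobutyric acid (isobutyric acid, LDA, THF, −78 to 0 °C, one further equivalent of base for the phenol) should give the β-hydroxy acid (5S)-5-[2,4-bis(benzyloxy)-6-hydroxyphenyl]-3-(cyclopent-3-en-1-yl)-3-hydroxy-2,2,7-trimethyloctanoic acid F2 (C3 epimers, of no consequence). Decarboxylative dehydration with N,N-dimethylformamide dineopentyl acetal (toluene, 80 °C) fixes the double bond between the carbinol carbon and the former α-carbon. The route is rejoined at 9.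

Step 1. Alkylation at the ring carbon between the two benzyloxy groups, double alkylation, or erosion of enantioselectivity with the aliphatic enal may occur. Fallback, setting out from 1: palladium-catalysed hydroarylation/lactonisation with ethyl propiolate (Pd(OAc)2, HCO2H, rt) should give 5,7-bis(benzyloxy)-2H-chromen-2-one F3. Copper-catalysed asymmetric conjugate addition of isobutylmagnesium bromide (CuBr·SMe2, a Josiphos-type ferrocenyl diphosphine, t-BuOMe, −72 °C, ligand enantiomer chosen for the 4S product) then leads directly to lactone 4, where the route is rejoined (steps 1 and 2 are replaced).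

**Further compounds**
F1 | step 6 | (2R,4S)-5,7-bis(benzyloxy)-2-(cyclopent-3-en-1-yl)-4-(2-methylpropyl)-2-[2-(phenylselanyl)propan-2-yl]chromane | CC(C)C[C@H]1C[C@@](C(C)(C)[Se]c2ccccc2)(Oc2cc(OCc3ccccc3)cc(OCc3ccccc3)c21)C1CC=CC1
F2 | step 5 | (5S)-5-[2,4-bis(benzyloxy)-6-hydroxyphenyl]-3-(cyclopent-3-en-1-yl)-3-hydroxy-2,2,7-trimethyloctanoic acid | CC(C)C[C@@H](CC(O)(C1CC=CC1)C(C)(C)C(=O)O)c1c(O)cc(OCc2ccccc2)cc1OCc1ccccc1
F3 | step 1 | 5,7-bis(benzyloxy)-2H-chromen-2-one | O=C1C=Cc2c(OCc3ccccc3)cc(OCc3ccccc3)cc2O1
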